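**Plan**
Labels: ring A is the 2,4,6-trioxygenated ring, ring C the 3,4,5-trioxygenated ring, ring B the central ring (B1 carries the ring A ether, B3 and B4 the hydroxyls, B5 the ring C ether).
Feature used: ring B has oxygens at B1 and B4 para to each other, with B3–O and B5–O flanking B4; this is the 4-alkoxyphenol pattern of a chromium carbene benzannulation in which B4 is the CO carbon.
Retrosynthesis: the seven O-alkyl bonds are cut first (back to 17); ring B is then cut at B1–B6, B5–B4 and B4–B3 into carbene 8 (B1–B3 with the ring A ether), ynol ether 15 (B5–B6 with the ring C ether) and one CO ligand (B4); 8 is cut at its carbene C–O and Cr=C bonds, 15 at its alkynyl C–O bond.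
Forward: rings A and C are bought; two two-step branches give 8 and 15; ring B is the only ring formed (step 5) and both diaryl ether links arrive with the partners; global dealkylation ends the route.
Stereochemistry: the target has no stereocentre; the Z geometry of the ethoxyvinyl unit is erased when ring B aromatises.

Key step: step 5

Assumption: (Z)-1-bromo-2-ethoxyethene, 2,4,6-trimethoxyphenol, 3,4,5-trimethoxyphenol and (for a fallback only) 5-bromo-3-ethoxy-2-hydroxybenzaldehyde are taken as purchasable; 8 and 15 are made shortly before step 5 and not stored.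

**Step 1**
Reactants: 1 chromium hexacarbonyl Cr(CO)6; 2 (Z)-1-bromo-2-ethoxyethene
Product: 5 tetramethylammonium pentacarbonyl[(Z)-3-ethoxy-1-oxidoprop-2-enylidene]chromate, via (Z)-2-ethoxyvinyllithium 3 (not isolated), via lithium acyl chromate 4 (not isolated)
Conditions: n-BuLi, Et2O, −78 °C; Cr(CO)6, THF, −78 to 0 °C; Me4NBr, H2O, 0 °C
Reagents that add atoms: tetramethylammonium bromide, C[N+](C)(C)C.[Br-]
Why: Bromine–lithium exchange at −78 °C gives the cis-vinyllithium 3, which keeps its geometry and does not lose lithium ethoxide at this temperature, its addition to a CO ligand of Cr(CO)6 is the Fischer acyl metalate synthesis, and cation exchange gives the tetramethylammonium salt that is the usual substrate for O-acylation.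

**Step 2**
Reactants: 5 tetramethylammonium pentacarbonyl[(Z)-3-ethoxy-1-oxidoprop-2-enylidene]chromate; 6 2,4,6-trimethoxyphenol
Product: 8 pentacarbonyl[(Z)-3-ethoxy-1-(2,4,6-trimethoxyphenoxy)prop-2-enylidene]chromium, via acetoxycarbene complex 7 (not isolated)
Conditions: AcBr, CH2Cl2, −40 °C; then 6, −40 to 0 °C
Reagents that add atoms: none
Why: O-Acylation of the acyl chromate gives the acetoxycarbene 7, an anhydride-like electrophile, and addition–elimination of the phenol at the carbene carbon (phenolysis of an acyloxycarbene complex, the standard entry to aryloxy Fischer carbenes) gives 8, the two ortho methoxy groups slowing but not blocking attack at this planar, strongly electrophilic carbon.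

**Step 3**
Reactants: 9 3,4,5-trimethoxyphenol; 10 trichloroethylene
Product: 12 5-{[(E)-1,2-dichloroethenyl]oxy}-1,2,3-trimethoxybenzene, via dichloroacetylene 11 (not isolated)
Conditions: K2CO3, DMF, 70 °C
Reagents that add atoms: none
Why: K2CO3 eliminates HCl from trichloroethylene to dichloroacetylene, to which the phenoxide adds in anti fashion to give the (E)-dichlorovinyl ether (the standard dichlorovinylation of phenols), and the electron-rich ring is untouched.

**Step 4**
Reactants: 12 5-{[(E)-1,2-dichloroethenyl]oxy}-1,2,3-trimethoxybenzene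
Product: 15 5-(ethynyloxy)-1,2,3-trimethoxybenzene, via chloroalkynyl ether 13 (not isolated), via lithium aryloxyacetylide 14 (not isolated)
Conditions: n-BuLi (2.2 equiv), Et2O, −78 to −40 °C; MeOH, −78 °C
Reagents that add atoms: none
Why: Vinylic deprotonation with loss of LiCl gives the chloroalkyne 13, chlorine–lithium exchange gives the acetylide 14 and methanol protonates it (the standard dichlorovinyl ether to ynol ether elimination), the low temperature keeping n-BuLi from metalating the trimethoxyaryl ring.

**Step 5**
Reactants: 8 pentacarbonyl[(Z)-3-ethoxy-1-(2,4,6-trimethoxyphenoxy)prop-2-enylidene]chromium; 15 5-(ethynyloxy)-1,2,3-trimethoxybenzene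
Product: 17 2-ethoxy-4-(2,4,6-trimethoxyphenoxy)-6-(3,4,5-trimethoxyphenoxy)phenol, via tricarbonylchromium arene complex 16 (not isolated)
Conditions: THF, 45 °C, Ar, slow addition of 15 (1.5 equiv); then air, EtOAc, rt
Reagents that add atoms: none
Why: Proposed new method: thermal loss of one CO from 8 lets the ynol ether 15 coordinate and insert into the Cr=C bond with its CH carbon bonding to the carbene carbon (B1–B6), giving an aryloxy-stabilised dienylcarbene; migration of a CO ligand onto the former alkyne carbon (B5–B4) gives a chromium-bound dienylketene, which closes onto the ethoxyvinyl terminus (B4–B3) and enolises to the tricarbonylchromium-bound phenol 16, freed as 17 by air. The closest known reaction type is the Dötz benzannulation of alkoxy(alkenyl)carbene complexes of zerovalent chromium with terminal alkynes; not established is the combination of an aryloxy group on the carbene carbon, a donor on the vinyl terminus and an ynol ether as the alkyne. Ring B is the only ring formed and it closes by six-electron (6π) electrocyclisation of the dienylketene; no stereocentre arises and the Z geometry of the vinyl ether is erased on aromatisation. The step needs one regiochemistry of insertion, and two features of 15 secure it: a terminal alkyne places its substituent away from the carbene carbon, and the oxygen polarises the triple bond so that the nucleophilic CH carbon attacks the electrophilic carbene carbon. It also needs CO insertion to outrun CO-free closure to a cyclopentadiene and ketene closure to a cyclobutenone or furan, which the alkenyl (not aryl) carbene, the weakly donating aryloxy groups and THF as coordinating solvent should favour, while slow addition of 15 limits its oligomerisation.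

**Step 6**
Reactants: 17 2-ethoxy-4-(2,4,6-trimethoxyphenoxy)-6-(3,4,5-trimethoxyphenoxy)phenol
Product: 18 3-(3,4,5-trihydroxyphenoxy)-5-(2,4,6-trihydroxyphenoxy)benzene-1,2-diol (CNP0216308.0)
Conditions: BBr3 (excess), CH2Cl2, −78 °C to rt; H2O, 0 °C
Reagents that add atoms: none
Why: BBr3 binds each alkyl aryl ether oxygen and bromide attacks the alkyl carbon (Lewis acid ether dealkylation), which removes the six methyl groups and the ethyl group, whereas the two diaryl ether links have no sp3 carbon on oxygen and stay intact.

**Compound list**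
1 | chromium hexacarbonyl, Cr(CO)6 | O=C=[Cr](=C=O)(=C=O)(=C=O)(=C=O)=C=O | starting material
2 | (Z)-1-bromo-2-ethoxyethene | CCO/C=C\Br | starting material
3 | (Z)-2-ethoxyvinyllithium | [Li]/C=C\OCC | intermediate
4 | lithium pentacarbonyl[(Z)-3-ethoxy-1-oxidoprop-2-enylidene]chromate | [Li+].CCO/C=C\C([O-])=[Cr](=C=O)(=C=O)(=C=O)(=C=O)=C=O | intermediate
5 | tetramethylammonium pentacarbonyl[(Z)-3-ethoxy-1-oxidoprop-2-enylidene]chromate | C[N+](C)(C)C.CCO/C=C\C([O-])=[Cr](=C=O)(=C=O)(=C=O)(=C=O)=C=O | intermediate
6 | 2,4,6-trimethoxyphenol | COc1cc(OC)c(O)c(OC)c1 | starting material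
7 | pentacarbonyl[(Z)-1-acetoxy-3-ethoxyprop-2-enylidene]chromium | CCO/C=C\C(OC(C)=O)=[Cr](=C=O)(=C=O)(=C=O)(=C=O)=C=O | intermediate
8 | pentacarbonyl[(Z)-3-ethoxy-1-(2,4,6-trimethoxyphenoxy)prop-2-enylidene]chromium | CCO/C=C\C(Oc1c(OC)cc(OC)cc1OC)=[Cr](=C=O)(=C=O)(=C=O)(=C=O)=C=O | intermediate
9 | 3,4,5-trimethoxyphenol | COc1cc(O)cc(OC)c1OC | starting material
10 | trichloroethylene | ClC=C(Cl)Cl | starting material
11 | dichloroacetylene | ClC#CCl | intermediate
12 | 5-{[(E)-1,2-dichloroethenyl]oxy}-1,2,3-trimethoxybenzene | Cl/C=C(/Cl)Oc1cc(OC)c(OC)c(OC)c1 | intermediate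
13 | 5-[(chloroethynyl)oxy]-1,2,3-trimethoxybenzene | ClC#COc1cc(OC)c(OC)c(OC)c1 | intermediate
14 | lithium (3,4,5-trimethoxyphenoxy)acetylide | [Li]C#COc1cc(OC)c(OC)c(OC)c1 | intermediate
15 | 5-(ethynyloxy)-1,2,3-trimethoxybenzene | C#COc1cc(OC)c(OC)c(OC)c1 | intermediate
16 | tricarbonyl[2-ethoxy-4-(2,4,6-trimethoxyphenoxy)-6-(3,4,5-trimethoxyphenoxy)phenol]chromium, Cr(CO)3 bound η6 to ring B (written as ligand plus Cr(CO)3 fragment) | CCOc1cc(Oc2c(OC)cc(OC)cc2OC)cc(Oc2cc(OC)c(OC)c(OC)c2)c1O.O=C=[Cr](=C=O)=C=O | intermediate
17 | 2-ethoxy-4-(2,4,6-trimethoxyphenoxy)-6-(3,4,5-trimethoxyphenoxy)phenol | CCOc1cc(Oc2c(OC)cc(OC)cc2OC)cc(Oc2cc(OC)c(OC)c(OC)c2)c1O | intermediate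
18 | 3-(3,4,5-trihydroxyphenoxy)-5-(2,4,6-trihydroxyphenoxy)benzene-1,2-diol | Oc1cc(O)c(Oc2cc(O)c(O)c(Oc3cc(O)c(O)c(O)c3)c2)c(O)c1 | target

**Count**
Total steps: 6. Longest linear sequence: 4 steps (1, 2, 5, 6 from Cr(CO)6; equally 3, 4, 5, 6 from 9).

**Steps most likely to fail**

1. Step 5 (Proposed new method). What may go wrong: after the ynol ether has inserted, the aryloxy-stabilised dienylcarbene takes up CO too slowly and closes without CO to a five-membered ring, the ketene closes to a four- or five-membered ring instead of the six-membered one, or the ynol ether oligomerises at chromium. The fallback uses known copper and peracid chemistry without chromium; it sets out from 6 and returns to the route at 17. Purchased 5-bromo-3-ethoxy-2-hydroxybenzaldehyde (ring B with bromine at B1 and the formyl group at B5) is benzylated (BnBr, K2CO3, DMF) to 2-(benzyloxy)-5-bromo-3-ethoxybenzaldehyde F1. Ullmann coupling of F1 with the hindered phenol 6 (CuI, picolinic acid, K3PO4, DMSO, 90 °C) should give 2-(benzyloxy)-3-ethoxy-5-(2,4,6-trimethoxyphenoxy)benzaldehyde F2. Baeyer–Villiger oxidation of this electron-rich aldehyde (mCPBA, CH2Cl2) should give 2-(benzyloxy)-3-ethoxy-5-(2,4,6-trimethoxyphenoxy)phenyl formate F3, which is hydrolysed (KOH, MeOH/H2O) to 2-(benzyloxy)-3-ethoxy-5-(2,4,6-trimethoxyphenoxy)phenol F4. A second Ullmann coupling with purchased 5-bromo-1,2,3-trimethoxybenzene (CuI, N,N-dimethylglycine, Cs2CO3, dioxane, 100 °C) should give 2-(benzyloxy)-1-ethoxy-5-(2,4,6-trimethoxyphenoxy)-3-(3,4,5-trimethoxyphenoxy)benzene F5. Hydrogenolysis (H2, Pd/C, EtOAc) gives 17, and step 6 follows unchanged.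

2. Step 2. What may go wrong: exchange of the hindered phenol at the carbene carbon is slower than thermal decay of the acetoxycarbene, or the phenol adds at the β-carbon of the vinylogous system. The fallback sets out from 5 and returns at 8. The acetoxycarbene 7 is generated as in step 2 and captured at −40 °C by the small nucleophile C6F5ONa to give the isolable active aryloxycarbene pentacarbonyl[(Z)-3-ethoxy-1-(pentafluorophenoxy)prop-2-enylidene]chromium F6. This is treated in THF at −20 °C to rt with sodium 2,4,6-trimethoxyphenoxide F7 (from 6 and NaH), which should displace the far less basic pentafluorophenoxide by addition–elimination and give 8. The hindered exchange thus runs on a carbene that tolerates the time and temperature it needs.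

3. Step 4. What may go wrong: hydration or oligomerisation of the terminal aryl ynol ether during work-up, concentration or storage, so that 15 does not reach step 5 intact. The fallback sets out from 12 and returns at 15. The acetylide 14, generated as in step 4, is silylated in the flask (i-Pr3SiOTf, −78 °C) to triisopropyl[(3,4,5-trimethoxyphenoxy)ethynyl]silane F8, a capped ynol ether that should survive chromatography and storage. Directly before step 5 the silyl group is removed (Bu4NF, THF, −20 °C), and the cold solution of 15 is passed through basic alumina and used at once.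

**Further compounds**
F1 | step 5 | 2-(benzyloxy)-5-bromo-3-ethoxybenzaldehyde | CCOc1cc(Br)cc(C=O)c1OCc1ccccc1
F2 | step 5 | 2-(benzyloxy)-3-ethoxy-5-(2,4,6-trimethoxyphenoxy)benzaldehyde | CCOc1cc(Oc2c(OC)cc(OC)cc2OC)cc(C=O)c1OCc1ccccc1
F3 | step 5 | 2-(benzyloxy)-3-ethoxy-5-(2,4,6-trimethoxyphenoxy)phenyl formate | CCOc1cc(Oc2c(OC)cc(OC)cc2OC)cc(OC=O)c1OCc1ccccc1
F4 | step 5 | 2-(benzyloxy)-3-ethoxy-5-(2,4,6-trimethoxyphenoxy)phenol | CCOc1cc(Oc2c(OC)cc(OC)cc2OC)cc(O)c1OCc1ccccc1
F5 | step 5 | 2-(benzyloxy)-1-ethoxy-5-(2,4,6-trimethoxyphenoxy)-3-(3,4,5-trimethoxyphenoxy)benzene | CCOc1cc(Oc2c(OC)cc(OC)cc2OC)cc(Oc2cc(OC)c(OC)c(OC)c2)c1OCc1ccccc1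
F6 | step 2 | pentacarbonyl[(Z)-3-ethoxy-1-(pentafluorophenoxy)prop-2-enylidene]chromium | CCO/C=C\C(Oc1c(F)c(F)c(F)c(F)c1F)=[Cr](=C=O)(=C=O)(=C=O)(=C=O)=C=O
F7 | step 2 | sodium 2,4,6-trimethoxyphenoxide | [Na+].COc1cc(OC)c([O-])c(OC)c1
F8 | step 4 | triisopropyl[(3,4,5-trimethoxyphenoxy)ethynyl]silane | CC(C)[Si](C#COc1cc(OC)c(OC)c(OC)c1)(C(C)C)C(C)C
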